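**Strategy.** The route rests on cutting the C2=C3 double bond of pyranone ring C. C3 is the α-carbon of the C4 aryl ketone on C4a, and C2 is a benzoyl carbon that can be parked as a benzoate on the C8a oxygen (the future O1). One thermal intramolecular ester Wittig olefination therefore forms C2=C3, closes ring C and completes the flavone under neutral conditions. Its precursor is a pentasubstituted benzene (ring A) carrying the keto ylide C(=O)CH=PPh3 flanked by a benzoate and a methoxyl, a para TIPS ether and the (S)-N-methylpiperidine, whose stereocentre is set earlier by a sulfinyl imine addition.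

Key step: step 11

Remark on the chemistry: ring atoms are numbered as in the flavone (O1, C2, C3, C4, C4a, C5 to C8, C8a; piperidine carbon C2'), and the Grignard addition of step 5 is assumed to follow the magnesium-chelate chair model usual for N-tert-butanesulfinyl aldimines in a non-coordinating solvent.

Step 1
Reactants: 1 2,4,6-trihydroxybenzaldehyde
Product: 2 2,6-dihydroxy-4-(methoxymethoxy)benzaldehyde
Conditions: MOMCl (1.05 equiv), K2CO3 (1.1 equiv), acetone, 0 °C to rt
Reagents that add atoms: chloromethyl methyl ether (MOMCl), COCCl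
Why: Williamson-type O-alkylation, in which the 4-hydroxyl (para to the formyl group and the only one not held in a hydrogen bond to it) is the most acidic and most accessible, so one equivalent of MOMCl should protect it selectively.

Step 2
Reactants: 2 2,6-dihydroxy-4-(methoxymethoxy)benzaldehyde
Product: 3 2-hydroxy-6-methoxy-4-(methoxymethoxy)benzaldehyde
Conditions: MeI (1.1 equiv), K2CO3 (1.1 equiv), acetone, rt
Reagents that add atoms: iodomethane, CI
Why: Williamson ether synthesis on two equivalent hydroxyls; once one is methylated the other is locked in a strong hydrogen bond to the aldehyde and is far less nucleophilic, so the reaction should stop at the monoether.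

Step 3
Reactants: 3 2-hydroxy-6-methoxy-4-(methoxymethoxy)benzaldehyde
Product: 4 2-methoxy-4-(methoxymethoxy)-6-(triisopropylsilyloxy)benzaldehyde
Conditions: TIPSCl (1.3 equiv), imidazole (2.5 equiv), 4-(dimethylamino)pyridine (cat.), DMF, rt to 40 °C
Reagents that add atoms: chlorotriisopropylsilane (TIPSCl), CC(C)[Si](Cl)(C(C)C)C(C)C
Why: Imidazole-mediated silylation of a phenol under near-neutral conditions that leave the MOM acetal intact; the bulky silyl ether later shields the neighbouring ring carbon (future C8).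

Step 4
Reactants: 4 2-methoxy-4-(methoxymethoxy)-6-(triisopropylsilyloxy)benzaldehyde; 5 (R)-2-methylpropane-2-sulfinamide
Product: 6 (R,E)-N-{[2-methoxy-4-(methoxymethoxy)-6-(triisopropylsilyloxy)phenyl]methylidene}-2-methylpropane-2-sulfinamide
Conditions: Ti(OEt)4 (2 equiv), THF, 60 °C
Reagents that add atoms: none
Why: Lewis acid-mediated condensation of an aldehyde with a primary sulfinamide, in which Ti(OEt)4 activates the hindered carbonyl and takes up the water, giving the E-aldimine with the sulfur configuration unchanged.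

Step 5
Reactants: 6 (R,E)-N-{[2-methoxy-4-(methoxymethoxy)-6-(triisopropylsilyloxy)phenyl]methylidene}-2-methylpropane-2-sulfinamide; 7 1-bromo-4-chlorobutane
Product: 9 (R)-N-{(1S)-5-chloro-1-[2-methoxy-4-(methoxymethoxy)-6-(triisopropylsilyloxy)phenyl]pentyl}-2-methylpropane-2-sulfinamide, via 4-chlorobutylmagnesium bromide 8 (not isolated)
Conditions: 7, Mg, Et2O, rt; then 6, CH2Cl2, −48 °C to rt; aq. NH4Cl
Reagents that add atoms: none
Why: Grignard 1,2-addition to an N-tert-butanesulfinyl aldimine (Mg inserts only into the C–Br bond of 7), in which magnesium is held by the sulfinyl oxygen in a six-membered chair transition state with the tert-butyl and aryl groups equatorial, so the alkyl group is delivered to the imine face that gives the S carbon from the R sulfur; the minor diastereomer should be removable by chromatography at this stage.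

Step 6
Reactants: 9 (R)-N-{(1S)-5-chloro-1-[2-methoxy-4-(methoxymethoxy)-6-(triisopropylsilyloxy)phenyl]pentyl}-2-methylpropane-2-sulfinamide
Product: 11 (2S)-2-[2-methoxy-4-(methoxymethoxy)-6-(triisopropylsilyloxy)phenyl]piperidine, via primary amine hydrochloride 10 (not isolated)
Conditions: HCl (4 M in dioxane, 2 equiv), MeOH, 0 °C; then K2CO3, NaI (cat.), MeCN, 60 °C
Reagents that add atoms: none
Why: Acid methanolysis of the N–S bond (much faster at 0 °C than loss of the aryl MOM or TIPS ether) frees the primary amine, which after basification should close the piperidine by intramolecular SN2 displacement of the primary chloride (6-exo-tet, iodide-assisted as in a Finkelstein exchange) without touching the stereocentre.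

Step 7
Reactants: 11 (2S)-2-[2-methoxy-4-(methoxymethoxy)-6-(triisopropylsilyloxy)phenyl]piperidine
Product: 12 (2S)-2-[2-methoxy-4-(methoxymethoxy)-6-(triisopropylsilyloxy)phenyl]-1-methylpiperidine
Conditions: aq. CH2O (37%), NaBH(OAc)3, ClCH2CH2Cl, rt
Reagents that add atoms: formaldehyde, C=O
Why: Reductive amination, in which formaldehyde gives the iminium ion of the secondary amine and NaBH(OAc)3 reduces it to the N-methyl tertiary amine without over-alkylation and without touching the ethers.

Step 8
Reactants: 12 (2S)-2-[2-methoxy-4-(methoxymethoxy)-6-(triisopropylsilyloxy)phenyl]-1-methylpiperidine; 13 2-chloro-N-methoxy-N-methylacetamide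
Product: 15 2-chloro-1-{2-methoxy-6-(methoxymethoxy)-3-[(2S)-1-methylpiperidin-2-yl]-4-(triisopropylsilyloxy)phenyl}ethan-1-one, via aryllithium 14 (not isolated)
Conditions: n-BuLi (1.2 equiv), THF, 0 °C; then 13, −78 °C; AcOH, −78 °C
Reagents that add atoms: none
Why: Directed ortho-metalation followed by Weinreb ketone synthesis, in which n-BuLi, held by the MOM and methoxy oxygens, removes the ring proton between them (future C4a) while the bulky TIPS ether shields the only other ring C–H, and the aryllithium adds once to the Weinreb amide to give a chelated adduct that releases the chloromethyl ketone only on acid quench.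

Step 9
Reactants: 15 2-chloro-1-{2-methoxy-6-(methoxymethoxy)-3-[(2S)-1-methylpiperidin-2-yl]-4-(triisopropylsilyloxy)phenyl}ethan-1-one
Product: 18 [2-hydroxy-6-methoxy-5-((S)-1-methylpiperidin-2-yl)-4-(triisopropylsilyloxy)benzoyl]methylenetriphenylphosphorane, via MOM phosphonium salt 16 (not isolated), via hydroxy phosphonium salt 17 (not isolated)
Conditions: HCl (1.0 equiv, in dioxane), PPh3 (1.5 equiv), MeCN, 60 °C; then HCl, MeOH, rt; then aq. Na2CO3 (pH about 10), CH2Cl2
Reagents that add atoms: triphenylphosphine, c1ccc(cc1)P(c1ccccc1)c1ccccc1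
Why: SN2 displacement of the α-chloride by PPh3 (phosphonium salt formation, with the amine masked as its hydrochloride so that it cannot quaternise), acid methanolysis of the MOM acetal next to the ketone and deprotonation of the acidic α-CH2 by carbonate should give the carbonyl-stabilised ylide, the MOM group being kept until the chloride is gone so that no benzofuranone can form.

Step 10
Reactants: 18 [2-hydroxy-6-methoxy-5-((S)-1-methylpiperidin-2-yl)-4-(triisopropylsilyloxy)benzoyl]methylenetriphenylphosphorane; 19 benzoyl chloride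
Product: 20 [2-(benzoyloxy)-6-methoxy-5-((S)-1-methylpiperidin-2-yl)-4-(triisopropylsilyloxy)benzoyl]methylenetriphenylphosphorane
Conditions: 19 (1.05 equiv), pyridine (3 equiv), CH2Cl2, 0 °C
Reagents that add atoms: none
Why: Acylation of a phenol with an acid chloride under pyridine, in which the phenolic oxygen (the most acidic site) reacts faster with the acylpyridinium species than the hindered, carbonyl-stabilised ylide carbon, so the benzoyl group is placed on the C8a oxygen.

Step 11
Reactants: 20 [2-(benzoyloxy)-6-methoxy-5-((S)-1-methylpiperidin-2-yl)-4-(triisopropylsilyloxy)benzoyl]methylenetriphenylphosphorane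
Product: 21 5-methoxy-6-[(2S)-1-methylpiperidin-2-yl]-2-phenyl-7-(triisopropylsilyloxy)-4H-chromen-4-one
Conditions: toluene (0.02 M), 110 °C
Reagents that add atoms: none
Why: On heating, the ylide carbon C3 of the stabilised phosphorane adds to the benzoate carbonyl carbon C2 held on the C8a oxygen, the betaine closes to an oxaphosphetane and this collapses with loss of Ph3PO to the C2=C3 double bond. The closest known reaction type is the intramolecular Wittig olefination of an ester carbonyl, by which (2-acyloxybenzoyl)methylenephosphoranes are turned into chromones and flavones. Ring C is closed by a 6-exo-trig addition (the attacked C=O lies outside the forming ring O1–C2–C3–C4–C4a–C8a), and the elimination then places the new double bond inside the ring and makes the pyranone aromatic. No stereocentre is formed, and the existing C2' centre should be safe because the medium is neutral and aprotic and all three ring A oxygens are capped (methyl ether, TIPS ether, benzoate), so no quinone-methide pathway is open at the benzylic C–N bond. The step needs olefination to win over bimolecular reaction and over simple O-to-C benzoyl transfer: the aryl ester is an activated carbonyl fixed within six-membered reach of C3, dilution disfavours intermolecular paths, and the irreversible loss of Ph3PO drains the betaine toward the pyranone.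

Step 12
Reactants: 21 5-methoxy-6-[(2S)-1-methylpiperidin-2-yl]-2-phenyl-7-(triisopropylsilyloxy)-4H-chromen-4-one
Product: 22 7-hydroxy-5-methoxy-6-[(2S)-1-methylpiperidin-2-yl]-2-phenyl-4H-chromen-4-one
Conditions: Bu4NF (1.2 equiv), AcOH (1.2 equiv), THF, 0 °C
Reagents that add atoms: none
Why: Fluoride-mediated desilylation driven by the strong Si–F bond, buffered with acetic acid at 0 °C so that the liberated phenol stays protonated and neither the pyranone nor the benzylic amine centre next to the free hydroxyl is exposed to base or heat.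

**Compound list**

1 | 2,4,6-trihydroxybenzaldehyde | O=Cc1c(O)cc(O)cc1O | starting material
2 | 2,6-dihydroxy-4-(methoxymethoxy)benzaldehyde | COCOc1cc(O)c(C=O)c(O)c1 | intermediate
3 | 2-hydroxy-6-methoxy-4-(methoxymethoxy)benzaldehyde | COCOc1cc(O)c(C=O)c(OC)c1 | intermediate
4 | 2-methoxy-4-(methoxymethoxy)-6-(triisopropylsilyloxy)benzaldehyde | COCOc1cc(OC)c(C=O)c(O[Si](C(C)C)(C(C)C)C(C)C)c1 | intermediate
5 | (R)-2-methylpropane-2-sulfinamide | CC(C)(C)[S@@](=O)N | starting material
6 | (R,E)-N-{[2-methoxy-4-(methoxymethoxy)-6-(triisopropylsilyloxy)phenyl]methylidene}-2-methylpropane-2-sulfinamide | CC(C)(C)[S@@](=O)/N=C/c1c(OC)cc(OCOC)cc1O[Si](C(C)C)(C(C)C)C(C)C | intermediate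
7 | 1-bromo-4-chlorobutane | ClCCCCBr | starting material
8 | 4-chlorobutylmagnesium bromide | ClCCCC[Mg]Br | intermediate
9 | (R)-N-{(1S)-5-chloro-1-[2-methoxy-4-(methoxymethoxy)-6-(triisopropylsilyloxy)phenyl]pentyl}-2-methylpropane-2-sulfinamide | CC(C)(C)[S@@](=O)N[C@@H](CCCCCl)c1c(OC)cc(OCOC)cc1O[Si](C(C)C)(C(C)C)C(C)C | intermediate
10 | (1S)-5-chloro-1-[2-methoxy-4-(methoxymethoxy)-6-(triisopropylsilyloxy)phenyl]pentan-1-amine hydrochloride | N[C@@H](CCCCCl)c1c(OC)cc(OCOC)cc1O[Si](C(C)C)(C(C)C)C(C)C.Cl | intermediate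
11 | (2S)-2-[2-methoxy-4-(methoxymethoxy)-6-(triisopropylsilyloxy)phenyl]piperidine | COCOc1cc(OC)c([C@@H]2CCCCN2)c(O[Si](C(C)C)(C(C)C)C(C)C)c1 | intermediate
12 | (2S)-2-[2-methoxy-4-(methoxymethoxy)-6-(triisopropylsilyloxy)phenyl]-1-methylpiperidine | COCOc1cc(OC)c([C@@H]2CCCCN2C)c(O[Si](C(C)C)(C(C)C)C(C)C)c1 | intermediate
13 | 2-chloro-N-methoxy-N-methylacetamide | CON(C)C(=O)CCl | starting material
14 | {2-methoxy-6-(methoxymethoxy)-3-[(2S)-1-methylpiperidin-2-yl]-4-(triisopropylsilyloxy)phenyl}lithium | COCOc1cc(O[Si](C(C)C)(C(C)C)C(C)C)c([C@@H]2CCCCN2C)c(OC)c1[Li] | intermediate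
15 | 2-chloro-1-{2-methoxy-6-(methoxymethoxy)-3-[(2S)-1-methylpiperidin-2-yl]-4-(triisopropylsilyloxy)phenyl}ethan-1-one | COCOc1cc(O[Si](C(C)C)(C(C)C)C(C)C)c([C@@H]2CCCCN2C)c(OC)c1C(=O)CCl | intermediate
16 | (2-{2-methoxy-6-(methoxymethoxy)-3-[(2S)-1-methylpiperidin-2-yl]-4-(triisopropylsilyloxy)phenyl}-2-oxoethyl)triphenylphosphonium chloride hydrochloride | COCOc1cc(O[Si](C(C)C)(C(C)C)C(C)C)c([C@@H]2CCCCN2C)c(OC)c1C(=O)C[P+](c1ccccc1)(c1ccccc1)c1ccccc1.[Cl-].Cl | intermediate
17 | (2-{6-hydroxy-2-methoxy-3-[(2S)-1-methylpiperidin-2-yl]-4-(triisopropylsilyloxy)phenyl}-2-oxoethyl)triphenylphosphonium chloride hydrochloride | COc1c([C@@H]2CCCCN2C)c(O[Si](C(C)C)(C(C)C)C(C)C)cc(O)c1C(=O)C[P+](c1ccccc1)(c1ccccc1)c1ccccc1.[Cl-].Cl | intermediate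
18 | [2-hydroxy-6-methoxy-5-((S)-1-methylpiperidin-2-yl)-4-(triisopropylsilyloxy)benzoyl]methylenetriphenylphosphorane | COc1c([C@@H]2CCCCN2C)c(O[Si](C(C)C)(C(C)C)C(C)C)cc(O)c1C(=O)C=P(c1ccccc1)(c1ccccc1)c1ccccc1 | intermediate
19 | benzoyl chloride | O=C(Cl)c1ccccc1 | starting material
20 | [2-(benzoyloxy)-6-methoxy-5-((S)-1-methylpiperidin-2-yl)-4-(triisopropylsilyloxy)benzoyl]methylenetriphenylphosphorane | COc1c([C@@H]2CCCCN2C)c(O[Si](C(C)C)(C(C)C)C(C)C)cc(OC(=O)c2ccccc2)c1C(=O)C=P(c1ccccc1)(c1ccccc1)c1ccccc1 | intermediate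
21 | 5-methoxy-6-[(2S)-1-methylpiperidin-2-yl]-2-phenyl-7-(triisopropylsilyloxy)-4H-chromen-4-one | COc1c([C@@H]2CCCCN2C)c(O[Si](C(C)C)(C(C)C)C(C)C)cc2oc(-c3ccccc3)cc(=O)c12 | intermediate
22 | 7-hydroxy-5-methoxy-6-[(2S)-1-methylpiperidin-2-yl]-2-phenyl-4H-chromen-4-one | COc1c([C@@H]2CCCCN2C)c(O)cc2oc(-c3ccccc3)cc(=O)c12 | target

Total step count: 12
Longest linear sequence: 12 steps (1 to 22)

**Steps most likely to fail**

Step 8. Three processes could spoil it: proton transfer from the α-chloro amide to the hindered, doubly flanked aryllithium (returning 12), metalation at the ring carbon next to the silyl ether, or self-quaternisation of the product while it is handled as the free amine. The fallback sets out from 12 and avoids the chloroketone altogether. Aryllithium 14, made as in step 8, would be quenched with CO2 to give 2-methoxy-6-(methoxymethoxy)-3-[(2S)-1-methylpiperidin-2-yl]-4-(triisopropylsilyloxy)benzoic acid F1. Activation with 1,1'-carbonyldiimidazole in THF would give the acyl imidazolide (1H-imidazol-1-yl){2-methoxy-6-(methoxymethoxy)-3-[(2S)-1-methylpiperidin-2-yl]-4-(triisopropylsilyloxy)phenyl}methanone F2, which needs no acid chloride next to the MOM acetal. Acylation of Ph3P=CH2 (2 equiv, from Ph3PCH3Br and NaN(SiMe3)2, THF) with F2 would give the MOM-protected keto ylide [2-methoxy-6-(methoxymethoxy)-3-((S)-1-methylpiperidin-2-yl)-4-(triisopropylsilyloxy)benzoyl]methylenetriphenylphosphorane F3. HCl in MeOH at rt followed by aq. Na2CO3 would remove the MOM group and come back to the route at 18.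

Step 5. Facial selectivity may be poor if the ortho methoxy oxygen competes with the sulfinyl oxygen for magnesium, and addition to the doubly ortho-substituted imine may be slow. The fallback sets out from 4 and sets the stereocentre by C–H instead of C–C bond formation. Addition of Grignard reagent 8 to the aldehyde would give racemic 5-chloro-1-[2-methoxy-4-(methoxymethoxy)-6-(triisopropylsilyloxy)phenyl]pentan-1-ol F4. Dess–Martin oxidation would give 5-chloro-1-[2-methoxy-4-(methoxymethoxy)-6-(triisopropylsilyloxy)phenyl]pentan-1-one F5. Condensation with 5 (Ti(OEt)4, THF, 75 °C) would give the ketimine (R,E)-N-{5-chloro-1-[2-methoxy-4-(methoxymethoxy)-6-(triisopropylsilyloxy)phenyl]pentylidene}-2-methylpropane-2-sulfinamide F6. Reduction with LiBH(s-Bu)3 at −78 °C, which attacks through an open transition state, is expected to deliver the (R)-sulfur, (S)-carbon diastereomer and so come back to the route at 9.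

Step 11. The benzoyl group may migrate from oxygen to the ylide carbon without loss of Ph3PO, or closure may be slowed by the twist that the two ortho substituents impose on the keto ylide. The fallback sets out from 12 and closes ring C at O1 instead. Aryllithium 14 would be added to 3-phenylprop-2-ynal at −78 °C to give 1-{2-methoxy-6-(methoxymethoxy)-3-[(2S)-1-methylpiperidin-2-yl]-4-(triisopropylsilyloxy)phenyl}-3-phenylprop-2-yn-1-ol F7 (both epimers at the carbinol carbon). MnO2 in CH2Cl2 would oxidise it to the ynone 1-{2-methoxy-6-(methoxymethoxy)-3-[(2S)-1-methylpiperidin-2-yl]-4-(triisopropylsilyloxy)phenyl}-3-phenylprop-2-yn-1-one F8. HCl in MeOH at rt would remove the MOM group to give 1-{6-hydroxy-2-methoxy-3-[(2S)-1-methylpiperidin-2-yl]-4-(triisopropylsilyloxy)phenyl}-3-phenylprop-2-yn-1-one F9. Et2NH in EtOH at rt should then close the ring by conjugate addition and 6-endo cyclisation through the β-amino enone, coming back to the route at 21.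

**Further compounds**

F1 | step 8 | 2-methoxy-6-(methoxymethoxy)-3-[(2S)-1-methylpiperidin-2-yl]-4-(triisopropylsilyloxy)benzoic acid | COCOc1cc(O[Si](C(C)C)(C(C)C)C(C)C)c([C@@H]2CCCCN2C)c(OC)c1C(=O)O
F2 | step 8 | (1H-imidazol-1-yl){2-methoxy-6-(methoxymethoxy)-3-[(2S)-1-methylpiperidin-2-yl]-4-(triisopropylsilyloxy)phenyl}methanone | COCOc1cc(O[Si](C(C)C)(C(C)C)C(C)C)c([C@@H]2CCCCN2C)c(OC)c1C(=O)n1ccnc1
F3 | step 8 | [2-methoxy-6-(methoxymethoxy)-3-((S)-1-methylpiperidin-2-yl)-4-(triisopropylsilyloxy)benzoyl]methylenetriphenylphosphorane | COCOc1cc(O[Si](C(C)C)(C(C)C)C(C)C)c([C@@H]2CCCCN2C)c(OC)c1C(=O)C=P(c1ccccc1)(c1ccccc1)c1ccccc1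
F4 | step 5 | 5-chloro-1-[2-methoxy-4-(methoxymethoxy)-6-(triisopropylsilyloxy)phenyl]pentan-1-ol (racemic) | OC(CCCCCl)c1c(OC)cc(OCOC)cc1O[Si](C(C)C)(C(C)C)C(C)C
F5 | step 5 | 5-chloro-1-[2-methoxy-4-(methoxymethoxy)-6-(triisopropylsilyloxy)phenyl]pentan-1-one | O=C(CCCCCl)c1c(OC)cc(OCOC)cc1O[Si](C(C)C)(C(C)C)C(C)C
F6 | step 5 | (R,E)-N-{5-chloro-1-[2-methoxy-4-(methoxymethoxy)-6-(triisopropylsilyloxy)phenyl]pentylidene}-2-methylpropane-2-sulfinamide | CC(C)(C)[S@@](=O)/N=C(\CCCCCl)c1c(OC)cc(OCOC)cc1O[Si](C(C)C)(C(C)C)C(C)C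
F7 | step 11 | 1-{2-methoxy-6-(methoxymethoxy)-3-[(2S)-1-methylpiperidin-2-yl]-4-(triisopropylsilyloxy)phenyl}-3-phenylprop-2-yn-1-ol (both carbinol epimers) | COCOc1cc(O[Si](C(C)C)(C(C)C)C(C)C)c([C@@H]2CCCCN2C)c(OC)c1C(O)C#Cc1ccccc1
F8 | step 11 | 1-{2-methoxy-6-(methoxymethoxy)-3-[(2S)-1-methylpiperidin-2-yl]-4-(triisopropylsilyloxy)phenyl}-3-phenylprop-2-yn-1-one | COCOc1cc(O[Si](C(C)C)(C(C)C)C(C)C)c([C@@H]2CCCCN2C)c(OC)c1C(=O)C#Cc1ccccc1
F9 | step 11 | 1-{6-hydroxy-2-methoxy-3-[(2S)-1-methylpiperidin-2-yl]-4-(triisopropylsilyloxy)phenyl}-3-phenylprop-2-yn-1-one | COc1c([C@@H]2CCCCN2C)c(O[Si](C(C)C)(C(C)C)C(C)C)cc(O)c1C(=O)C#Cc1ccccc1
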